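**Plan**

- Retrosynthesis first adjusts the periphery: the C19–O acyl bond, the C12–C13 bond to the butenolide and the oxidation levels at C3 and C6. What remains is the ring-fusion enone C6(=O)–C5=C10, which ring A (C1–C5, C10) and ring B (C5–C10) share.
- That enone is the alkyne–carbonyl metathesis product of a ten-membered ring in which a C5≡C6 alkyne lies across from a C10 ketone, flanked by the quaternary carbons C4 and C9. Cutting C5–C10 therefore opens both rings at once.
- The ten-membered ring is cut at C6–C7 (alkynyl iodide plus aldehyde, then C7 deoxygenation) and at C1–C10 (alkyllithium plus lactone). This gives a western C1–C6 iodide and an eastern C7–C12 lactone.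
- Forward: the halves are joined at C1–C10, the macrocycle is closed at C6–C7, and rings A and B then arise together by transannular C5–C10 bonding. The C6 alcohol, butenolide, C19 ester and C3 ketone follow.
- Stereochemistry: C4 (with a sacrificial C3 carbinol) comes from an iridium-catalysed anti-selective tert-(hydroxy)prenylation. C8 comes from (R)-4-methylbutyrolactone, C9 from alkylation of its enolate anti to the C8 methyl, and C6 from a reagent-controlled CBS reduction.

Key step: step 16

Numbering: clerodane numbers are used throughout (C17 = methyl on C8, C18 = methyl on C4, C19 = CH2O on C4, C20 = methyl on C9, C11–C12 = chain on C9, C13–C16 = butenolide).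

Assumption: the (R)-configured bisphosphine is taken to give the (3S) carbinol in step 1, by analogy with related iridium-catalysed carbonyl allylations; if the first run shows the opposite sense, the (S)-ligand is used and nothing else changes.

**Route**

Step 1
Reactants: 1 3-[(4-methoxybenzyl)oxy]propan-1-ol; 2 2-methyl-2-vinyloxirane (isoprene monoxide, racemic)
Product: 3 (2S,3S)-2-ethenyl-5-[(4-methoxybenzyl)oxy]-2-methylpentane-1,3-diol
Conditions: π-allyliridium C,O-benzoate catalyst made from [Ir(cod)Cl]2, (R)-Tol-BINAP, 4-cyano-3-nitrobenzoic acid and allyl acetate (5 mol %), K3PO4 (5 mol %), 2 (3 equiv), THF, 60 °C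
Reagents that add atoms: none
Why: Iridium-catalysed transfer-hydrogenative carbonyl tert-(hydroxy)prenylation, in which the alcohol is dehydrogenated in situ, ring-opened isoprene oxide adds as an (E)-σ-allyl through a chair-like transition state so that the hydroxymethyl group ends anti and the methyl group syn to the new C3 hydroxyl, and the chiral ligand fixes the absolute sense of C3 and of the quaternary C4.

Step 2
Reactants: 3 (2S,3S)-2-ethenyl-5-[(4-methoxybenzyl)oxy]-2-methylpentane-1,3-diol
Product: 4 (4S,5S)-2,2-di-tert-butyl-5-ethenyl-4-{2-[(4-methoxybenzyl)oxy]ethyl}-5-methyl-1,3,2-dioxasilinane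
Conditions: tBu2Si(OTf)2, 2,6-lutidine, CH2Cl2, 0 °C
Reagents that add atoms: di-tert-butylsilyl bis(trifluoromethanesulfonate), CC(C)(C)[Si](OS(=O)(=O)C(F)(F)F)(OS(=O)(=O)C(F)(F)F)C(C)(C)C
Why: Cyclic silylene formation closes the 1,3-diol to a six-membered dioxasilinane that should tolerate the organolithium, oxidative, radical and Lewis-acidic steps ahead and is later cleaved by fluoride faster than a secondary silyl ether.

Step 3
Reactants: 4 (4S,5S)-2,2-di-tert-butyl-5-ethenyl-4-{2-[(4-methoxybenzyl)oxy]ethyl}-5-methyl-1,3,2-dioxasilinane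
Product: 5 (4S,5S)-2,2-di-tert-butyl-4-{2-[(4-methoxybenzyl)oxy]ethyl}-5-methyl-1,3,2-dioxasilinane-5-carbaldehyde
Conditions: OsO4 (2 mol %), NaIO4 (4 equiv), 2,6-lutidine, 1,4-dioxane/H2O, rt
Reagents that add atoms: osmium tetroxide, O=[Os](=O)(=O)=O (oxygen donor, regenerated by sodium periodate, [Na+].[O-]I(=O)(=O)=O)
Why: Lemieux–Johnson oxidative cleavage of the monosubstituted alkene spares the PMB ether, which ozone would attack, and gives an aldehyde without α-hydrogen, so C4 cannot epimerise.

Step 4
Reactants: 5 (4S,5S)-2,2-di-tert-butyl-4-{2-[(4-methoxybenzyl)oxy]ethyl}-5-methyl-1,3,2-dioxasilinane-5-carbaldehyde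
Product: 6 (4S,5S)-2,2-di-tert-butyl-5-(2,2-dibromoethenyl)-4-{2-[(4-methoxybenzyl)oxy]ethyl}-5-methyl-1,3,2-dioxasilinane
Conditions: CBr4, PPh3, Zn dust, CH2Cl2, rt
Reagents that add atoms: carbon tetrabromide, BrC(Br)(Br)Br
Why: Corey–Fuchs dibromo-olefination (Wittig reaction of the ylide made from CBr4, PPh3 and Zn) works on hindered non-enolisable aldehydes, and the zinc variant keeps the medium free of acid.

Step 5
Reactants: 6 (4S,5S)-2,2-di-tert-butyl-5-(2,2-dibromoethenyl)-4-{2-[(4-methoxybenzyl)oxy]ethyl}-5-methyl-1,3,2-dioxasilinane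
Product: 8 (4S,5S)-2,2-di-tert-butyl-4-{2-[(4-methoxybenzyl)oxy]ethyl}-5-methyl-5-[(trimethylsilyl)ethynyl]-1,3,2-dioxasilinane, via lithium acetylide 7 (not isolated)
Conditions: n-BuLi (2.2 equiv), THF, −78 °C; then Me3SiCl, −78 °C to rt
Reagents that add atoms: chlorotrimethylsilane, C[Si](C)(C)Cl
Why: In the second stage of the Corey–Fuchs sequence, bromine–lithium exchange and Fritsch–Buttenberg–Wiechell-type loss of LiBr give the C5≡C6 alkyne, a second equivalent of base gives the acetylide, and C-silylation masks the acidic C–H that would otherwise quench the alkyllithium of step 10.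

Step 6
Reactants: 8 (4S,5S)-2,2-di-tert-butyl-4-{2-[(4-methoxybenzyl)oxy]ethyl}-5-methyl-5-[(trimethylsilyl)ethynyl]-1,3,2-dioxasilinane
Product: 9 2-{(4S,5S)-2,2-di-tert-butyl-5-methyl-5-[(trimethylsilyl)ethynyl]-1,3,2-dioxasilinan-4-yl}ethan-1-ol
Conditions: DDQ, CH2Cl2/pH 7 phosphate buffer, 0 °C
Reagents that add atoms: none
Why: Oxidative cleavage of the p-methoxybenzyl ether by DDQ (hydride abstraction, then hydrolysis of the oxocarbenium ion) should leave the silylene and the alkynylsilane untouched.

Step 7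
Reactants: 9 2-{(4S,5S)-2,2-di-tert-butyl-5-methyl-5-[(trimethylsilyl)ethynyl]-1,3,2-dioxasilinan-4-yl}ethan-1-ol
Product: 10 (4S,5S)-2,2-di-tert-butyl-4-(2-iodoethyl)-5-methyl-5-[(trimethylsilyl)ethynyl]-1,3,2-dioxasilinane
Conditions: I2, PPh3, imidazole, CH2Cl2, 0 °C to rt
Reagents that add atoms: iodine, II
Why: Appel-type iodination of the unhindered primary alcohol through its alkoxyphosphonium salt proceeds by SN2 displacement under near-neutral conditions.

Step 8
Reactants: 11 (R)-4-methyldihydrofuran-2(3H)-one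
Product: 13 (3R,4R)-3,4-dimethyldihydrofuran-2(3H)-one, via lithium enolate 12 (not isolated)
Conditions: LiN(iPr)2, THF, −78 °C; then MeI
Reagents that add atoms: iodomethane, CI
Why: In this kinetic enolate alkylation of the lactone, iodomethane approaches anti to the C8 methyl group to give the trans isomer, although this centre is enolised again in step 9.

Step 9
Reactants: 13 (3R,4R)-3,4-dimethyldihydrofuran-2(3H)-one
Product: 15 (3R,4R)-3-(2-chloroethyl)-3,4-dimethyldihydrofuran-2(3H)-one, via lithium enolate 14 (not isolated)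
Conditions: LiN(iPr)2, THF, −78 °C; then BrCH2CH2Cl, DMPU, −78 to 0 °C
Reagents that add atoms: 1-bromo-2-chloroethane, ClCCBr
Why: Enolate alkylation creates the quaternary C9, because the planar enolate is attacked at the C–Br end of the dihalide on the face anti to the adjacent C8 methyl group, so the chloroethyl chain ends trans and the C9 methyl cis to it, which is the (9R) configuration of the target.

Step 10
Reactants: 10 (4S,5S)-2,2-di-tert-butyl-4-(2-iodoethyl)-5-methyl-5-[(trimethylsilyl)ethynyl]-1,3,2-dioxasilinane; 15 (3R,4R)-3-(2-chloroethyl)-3,4-dimethyldihydrofuran-2(3H)-one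
Product: 17 (4R,5R)-4-(2-chloroethyl)-1-{(4S,5S)-2,2-di-tert-butyl-5-methyl-5-[(trimethylsilyl)ethynyl]-1,3,2-dioxasilinan-4-yl}-6-hydroxy-4,5-dimethylhexan-3-one (C10 ketone with free C7–OH and its five-membered lactol in equilibrium), via primary alkyllithium 16 (not isolated)
Conditions: 10, t-BuLi (2.1 equiv), Et2O/pentane, −78 °C; then 15, −78 to −40 °C; AcOH, −78 °C
Reagents that add atoms: none
Why: Iodine–lithium exchange is followed by acylation of the primary alkyllithium by the lactone, where the lithium lactolate is stable at low temperature and the quaternary α-carbon prevents enolisation, so the C10 ketone appears only on work-up and a second addition is avoided.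

Step 11
Reactants: 17 hydroxy ketone with C6–SiMe3
Product: 18 (4R,5R)-4-(2-chloroethyl)-1-[(4S,5S)-2,2-di-tert-butyl-5-(iodoethynyl)-5-methyl-1,3,2-dioxasilinan-4-yl]-6-hydroxy-4,5-dimethylhexan-3-one
Conditions: N-iodosuccinimide, AgNO3 (10 mol %), acetone, rt, dark
Reagents that add atoms: N-iodosuccinimide, O=C1CCC(=O)N1I
Why: Silver-catalysed iododesilylation of the alkynylsilane converts the C–Si bond directly into the C–I bond needed for chromium insertion and should not touch the alcohol or the ketone.

Step 12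
Reactants: 18 iodoalkyne hydroxy ketone
Product: 19 (2R,3R)-3-(2-chloroethyl)-6-[(4S,5S)-2,2-di-tert-butyl-5-(iodoethynyl)-5-methyl-1,3,2-dioxasilinan-4-yl]-2,3-dimethyl-4-oxohexanal
Conditions: Dess–Martin periodinane, NaHCO3, CH2Cl2, 0 °C to rt
Reagents that add atoms: none
Why: Dess–Martin oxidation of the open hydroxy-ketone tautomer to the C7 aldehyde under buffered, non-basic conditions should keep the α-stereocentre C8 intact.

Step 13
Reactants: 19 iodoalkyne keto aldehyde
Product: 20 ten-membered 5-yn-10-one with 7-OH (both C7 epimers), 3,19-O-(di-tert-butylsilylene), 4-Me, 8-Me, 9-Me and 9-(2-chloroethyl)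
Conditions: CrCl2 (8 equiv), NiCl2 (2 mol %), degassed THF, rt, slow addition of 19 (about 2 mM final)
Reagents that add atoms: none
Why: In this intramolecular Nozaki–Hiyama–Kishi reaction the alkynyl iodide adds oxidatively to zerovalent nickel and transmetalates to chromium, and the trivalent alkynylchromium attacks only the aldehyde under base-free conditions that neither enolise the ketone nor epimerise C8; the new C7 carbinol forms without control and is removed in step 15.

Step 14
Reactants: 20 macrocyclic propargylic alcohol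
Product: 21 O-(imidazol-1-ylthiocarbonyl) derivative of 20 at C7
Conditions: 1,1'-thiocarbonyldiimidazole, 4-(dimethylamino)pyridine (cat.), CH2Cl2, 40 °C
Reagents that add atoms: 1,1'-thiocarbonyldiimidazole, S=C(n1ccnc1)n1ccnc1
Why: Thioacylation of the secondary propargylic alcohol installs the radical-accepting group for the Barton–McCombie deoxygenation.

Step 15
Reactants: 21 C7 thiocarbonylimidazolide
Product: 22 ten-membered 5-yn-10-one (C7 = CH2) with 3,19-O-(di-tert-butylsilylene), 4-Me, 8-Me, 9-Me and 9-(2-chloroethyl)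
Conditions: Bu3SnH, Et3B (cat.), air, toluene, rt
Reagents that add atoms: none
Why: In this Barton–McCombie deoxygenation, stannyl radical addition to sulfur and C–O fragmentation give a propargylic radical that should take hydrogen at C7, because the other terminus C5 is shielded by quaternary C4 and would lead to a strained cyclic allene; initiation at room temperature avoids a thermal [3,3] shift, and both C7 epimers converge.

Step 16
Reactants: 22 ten-membered 5-yn-10-one
Product: 23 6-oxo-5(10)-ene decalin with 3,19-O-(di-tert-butylsilylene), 4-Me, 8-Me, 9-Me and 9-(2-chloroethyl)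
Conditions: BF3·OEt2 (1.5 equiv), CH2Cl2, −78 to 0 °C
Reagents that add atoms: none
Why: BF3 binds the C10 ketone, the only carbonyl of 22; the alkyne carbon C5 attacks it across the ring, the incipient vinyl cation at C6 is captured by the same oxygen to give a boron-bound oxetene, and ring opening of that oxetene turns C5–C10 into the tetrasubstituted alkene and places the oxygen on C6 (alkyne–carbonyl metathesis). The closest known reaction is the acid-promoted transannular cyclisation of cyclodec-5-ynone to bicyclo[4.4.0]dec-1(6)-en-2-one, of which 22 is a substituted member. The single new C5–C10 bond closes both rings: ring A (C10, C1–C5) by a 6-exo attack in which the alkyne lies outside the new ring, and ring B (C5–C10) by the complementary 6-endo closure in which C6 lies inside it. No stereocentre is formed, since C5, C6 and C10 all end sp2, and C3, C4, C8 and C9 are not epimerisable under Lewis acid. The step needs regioselectivity (C5 versus C6 as the nucleophile) and chemoselectivity: bonding through C6 would give a strained five-/seven-membered bicycle, whereas bonding through C5 gives two six-membered rings, and because the diol is tied up as a silylene and the side chain ends in an inert chloride, C10 is the only Lewis-basic site whose activation leads anywhere.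

Step 17
Reactants: 23 6-oxo-5(10)-ene decalin
Product: 24 (6S)-6-hydroxy-5(10)-ene decalin (silylene and chloroethyl chain unchanged)
Conditions: (R)-2-methyl-CBS-oxazaborolidine [(R)-1-methyl-3,3-diphenyltetrahydro-1H,3H-pyrrolo[1,2-c][1,3,2]oxazaborole] (0.5 equiv), catecholborane, toluene, −78 °C
Reagents that add atoms: none
Why: In this Corey–Bakshi–Shibata reduction the fully substituted alkenyl carbon C5 acts as the large and the C7 methylene as the small carbonyl substituent, so the (R)-oxazaborolidine should deliver hydride to the face that gives the (6S) alcohol and override any bias from the ring substituents.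

Step 18
Reactants: 24 (6S)-allylic alcohol
Product: 25 (6S)-6-(tert-butyldimethylsilyloxy)-5(10)-ene decalin
Conditions: TBSOTf, 2,6-lutidine, CH2Cl2, −78 °C
Reagents that add atoms: tert-butyldimethylsilyl trifluoromethanesulfonate, CC(C)(C)[Si](C)(C)OS(=O)(=O)C(F)(F)F
Why: Silylation of the hindered allylic alcohol with the silyl triflate under buffered conditions protects C6–OH for the later C3 oxidation.

Step 19
Reactants: 25 C6 silyl ether with C12–Cl
Product: 26 C12 iodide of 25
Conditions: NaI, acetone, reflux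
Reagents that add atoms: sodium iodide, [Na+].[I-]
Why: Finkelstein halide exchange at the unhindered primary C12 (SN2, driven by precipitation of NaCl) gives the iodide needed for zinc insertion.

Step 20
Reactants: 26 C12 iodide; 27 4-bromofuran-2(5H)-one
Product: 29 butenolide (C12–C13 joined; 6-OTBS and 3,19-O-silylene retained), via alkylzinc iodide 28 (not isolated)
Conditions: Zn dust, LiCl, THF, 40 °C; then 27, Pd(PPh3)4 (5 mol %), THF, rt to 50 °C
Reagents that add atoms: none
Why: In this Negishi cross-coupling, LiCl-assisted zinc insertion into the primary C–I bond gives an alkylzinc iodide that tolerates the silyl ethers, and palladium-catalysed sp3–sp2 coupling with the activated β-bromo butenolide forms C12–C13.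

Step 21
Reactants: 29 butenolide with 3,19-O-silylene
Product: 30 3,19-diol with 6-OTBS and butenolide
Conditions: HF·pyridine, pyridine, THF, 0 °C
Reagents that add atoms: none
Why: Fluoride cleavage of the cyclic dialkoxysilane with pyridine-buffered HF·pyridine at 0 °C is much faster than cleavage of the hindered secondary TBS ether at C6, a selectivity well known from ribonucleoside chemistry.

Step 22
Reactants: 31 3-(4-hydroxyphenyl)propanoic acid
Product: 33 3-[4-(tert-butyldimethylsilyloxy)phenyl]propanoic acid, via silyl ester 32 (not isolated)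
Conditions: TBSCl (2.2 equiv), imidazole, DMF, rt; then AcOH/THF/H2O, rt
Reagents that add atoms: tert-butyldimethylsilyl chloride, CC(C)(C)[Si](C)(C)Cl
Why: Silylation of both acidic OH groups followed by hydrolysis of the labile silyl ester leaves the phenol protected as its TBS ether, so the acid cannot self-acylate in step 23.

Step 23
Reactants: 30 3,19-diol; 33 3-[4-(tert-butyldimethylsilyloxy)phenyl]propanoic acid
Product: 34 C19 ester with free C3–OH, 6-OTBS and aryl OTBS
Conditions: N-(3-dimethylaminopropyl)-N'-ethylcarbodiimide hydrochloride, 4-(dimethylamino)pyridine (cat.), 33 (1.05 equiv), CH2Cl2, 0 °C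
Reagents that add atoms: none
Why: In this Steglich-type carbodiimide esterification the primary C19–OH should react much faster than the secondary C3–OH, which is flanked by quaternary C4, when about one equivalent of acid is used at 0 °C.

Step 24
Reactants: 34 C19 ester with free C3–OH
Product: 35 C3 ketone with 6-OTBS and aryl OTBS
Conditions: Dess–Martin periodinane, NaHCO3, CH2Cl2, 0 °C to rt
Reagents that add atoms: none
Why: Dess–Martin oxidation converts the remaining secondary alcohol to the C3 ketone, and since C4 is quaternary the β-acyloxy ketone can neither eliminate nor epimerise.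

Step 25
Reactants: 35 bis-silyl ether of the target
Product: 36 CNP0301014.1
Conditions: HF·pyridine, THF, 0 °C to rt
Reagents that add atoms: none
Why: Fluoride-mediated cleavage of the aryl and the allylic TBS ethers under non-basic conditions should free the phenol and C6–OH without touching the esters, the butenolide or the acid-sensitive allylic alcohol.

**Compound list**

1 | 3-[(4-methoxybenzyl)oxy]propan-1-ol | OCCCOCc1ccc(OC)cc1 | starting material
2 | 2-methyl-2-vinyloxirane (racemic) | CC1(C=C)CO1 | starting material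
3 | (2S,3S)-2-ethenyl-5-[(4-methoxybenzyl)oxy]-2-methylpentane-1,3-diol | COc1ccc(COCC[C@H](O)[C@](C=C)(C)CO)cc1 | intermediate
4 | (4S,5S)-2,2-di-tert-butyl-5-ethenyl-4-{2-[(4-methoxybenzyl)oxy]ethyl}-5-methyl-1,3,2-dioxasilinane | COc1ccc(COCC[C@@H]2O[Si](C(C)(C)C)(C(C)(C)C)OC[C@]2(C)C=C)cc1 | intermediate
5 | (4S,5S)-2,2-di-tert-butyl-4-{2-[(4-methoxybenzyl)oxy]ethyl}-5-methyl-1,3,2-dioxasilinane-5-carbaldehyde | COc1ccc(COCC[C@@H]2O[Si](C(C)(C)C)(C(C)(C)C)OC[C@]2(C)C=O)cc1 | intermediate
6 | (4S,5S)-2,2-di-tert-butyl-5-(2,2-dibromoethenyl)-4-{2-[(4-methoxybenzyl)oxy]ethyl}-5-methyl-1,3,2-dioxasilinane | COc1ccc(COCC[C@@H]2O[Si](C(C)(C)C)(C(C)(C)C)OC[C@]2(C)C=C(Br)Br)cc1 | intermediate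
7 | lithium acetylide of the C5≡C6 alkyne (silylene, PMB ether) | COc1ccc(COCC[C@@H]2O[Si](C(C)(C)C)(C(C)(C)C)OC[C@]2(C)C#C[Li])cc1 | intermediate (not isolated)
8 | (4S,5S)-2,2-di-tert-butyl-4-{2-[(4-methoxybenzyl)oxy]ethyl}-5-methyl-5-[(trimethylsilyl)ethynyl]-1,3,2-dioxasilinane | COc1ccc(COCC[C@@H]2O[Si](C(C)(C)C)(C(C)(C)C)OC[C@]2(C)C#C[Si](C)(C)C)cc1 | intermediate
9 | 2-{(4S,5S)-2,2-di-tert-butyl-5-methyl-5-[(trimethylsilyl)ethynyl]-1,3,2-dioxasilinan-4-yl}ethan-1-ol | OCC[C@@H]1O[Si](C(C)(C)C)(C(C)(C)C)OC[C@]1(C)C#C[Si](C)(C)C | intermediate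
10 | (4S,5S)-2,2-di-tert-butyl-4-(2-iodoethyl)-5-methyl-5-[(trimethylsilyl)ethynyl]-1,3,2-dioxasilinane | ICC[C@@H]1O[Si](C(C)(C)C)(C(C)(C)C)OC[C@]1(C)C#C[Si](C)(C)C | intermediate
11 | (R)-4-methyldihydrofuran-2(3H)-one | C[C@H]1COC(=O)C1 | starting material
12 | lithium enolate of 11 | C[C@H]1COC(O[Li])=C1 | intermediate (not isolated)
13 | (3R,4R)-3,4-dimethyldihydrofuran-2(3H)-one | C[C@H]1COC(=O)[C@@H]1C | intermediate
14 | lithium enolate of 13 | C[C@H]1COC(O[Li])=C1C | intermediate (not isolated)
15 | (3R,4R)-3-(2-chloroethyl)-3,4-dimethyldihydrofuran-2(3H)-one | C[C@H]1COC(=O)[C@]1(C)CCCl | intermediate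
16 | primary alkyllithium from 10 | [Li]CC[C@@H]1O[Si](C(C)(C)C)(C(C)(C)C)OC[C@]1(C)C#C[Si](C)(C)C | intermediate (not isolated)
17 | (4R,5R)-4-(2-chloroethyl)-1-{(4S,5S)-2,2-di-tert-butyl-5-methyl-5-[(trimethylsilyl)ethynyl]-1,3,2-dioxasilinan-4-yl}-6-hydroxy-4,5-dimethylhexan-3-one | ClCC[C@](C)([C@@H](C)CO)C(=O)CC[C@@H]1O[Si](C(C)(C)C)(C(C)(C)C)OC[C@]1(C)C#C[Si](C)(C)C | intermediate
18 | (4R,5R)-4-(2-chloroethyl)-1-[(4S,5S)-2,2-di-tert-butyl-5-(iodoethynyl)-5-methyl-1,3,2-dioxasilinan-4-yl]-6-hydroxy-4,5-dimethylhexan-3-one | ClCC[C@](C)([C@@H](C)CO)C(=O)CC[C@@H]1O[Si](C(C)(C)C)(C(C)(C)C)OC[C@]1(C)C#CI | intermediate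
19 | (2R,3R)-3-(2-chloroethyl)-6-[(4S,5S)-2,2-di-tert-butyl-5-(iodoethynyl)-5-methyl-1,3,2-dioxasilinan-4-yl]-2,3-dimethyl-4-oxohexanal | ClCC[C@](C)([C@@H](C)C=O)C(=O)CC[C@@H]1O[Si](C(C)(C)C)(C(C)(C)C)OC[C@]1(C)C#CI | intermediate
20 | ten-membered 7-hydroxy-5-yn-10-one (C7 epimers), 3,19-O-(di-tert-butylsilylene), 9-(2-chloroethyl); C3, C4, C8, C9 as in 17 | OC1C#C[C@@]2(C)CO[Si](C(C)(C)C)(C(C)(C)C)O[C@H]2CCC(=O)[C@](C)(CCCl)[C@H]1C | intermediate
21 | C7 O-(imidazol-1-ylthiocarbonyl) derivative of 20 | S=C(OC1C#C[C@@]2(C)CO[Si](C(C)(C)C)(C(C)(C)C)O[C@H]2CCC(=O)[C@](C)(CCCl)[C@H]1C)n1ccnc1 | intermediate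
22 | ten-membered 5-yn-10-one, 3,19-O-(di-tert-butylsilylene), 9-(2-chloroethyl) (key-step precursor) | C1C#C[C@@]2(C)CO[Si](C(C)(C)C)(C(C)(C)C)O[C@H]2CCC(=O)[C@](C)(CCCl)[C@H]1C | intermediate
23 | 6-oxo-5(10)-ene decalin, 3,19-O-(di-tert-butylsilylene), 9-(2-chloroethyl) (key-step product) | C[C@H]1CC(=O)C2=C(CC[C@@H]3O[Si](C(C)(C)C)(C(C)(C)C)OC[C@]23C)[C@]1(C)CCCl | intermediate
24 | (6S)-6-hydroxy-5(10)-ene decalin, silylene, chloroethyl | C[C@H]1C[C@H](O)C2=C(CC[C@@H]3O[Si](C(C)(C)C)(C(C)(C)C)OC[C@]23C)[C@]1(C)CCCl | intermediate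
25 | (6S)-6-(tert-butyldimethylsilyloxy) decalin, silylene, chloroethyl | C[C@H]1C[C@H](O[Si](C)(C)C(C)(C)C)C2=C(CC[C@@H]3O[Si](C(C)(C)C)(C(C)(C)C)OC[C@]23C)[C@]1(C)CCCl | intermediate
26 | C12 iodide of 25 | C[C@H]1C[C@H](O[Si](C)(C)C(C)(C)C)C2=C(CC[C@@H]3O[Si](C(C)(C)C)(C(C)(C)C)OC[C@]23C)[C@]1(C)CCI | intermediate
27 | 4-bromofuran-2(5H)-one | BrC1=CC(=O)OC1 | starting material
28 | alkylzinc iodide from 26 | C[C@H]1C[C@H](O[Si](C)(C)C(C)(C)C)C2=C(CC[C@@H]3O[Si](C(C)(C)C)(C(C)(C)C)OC[C@]23C)[C@]1(C)CC[Zn]I | intermediate (not isolated)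
29 | butenolide with 6-OTBS and 3,19-O-silylene | C[C@H]1C[C@H](O[Si](C)(C)C(C)(C)C)C2=C(CC[C@@H]3O[Si](C(C)(C)C)(C(C)(C)C)OC[C@]23C)[C@]1(C)CCC1=CC(=O)OC1 | intermediate
30 | 3,19-diol with 6-OTBS and butenolide | C[C@H]1C[C@H](O[Si](C)(C)C(C)(C)C)C2=C(CC[C@H](O)[C@]2(C)CO)[C@]1(C)CCC1=CC(=O)OC1 | intermediate
31 | 3-(4-hydroxyphenyl)propanoic acid | OC(=O)CCc1ccc(O)cc1 | starting material
32 | tert-butyldimethylsilyl 3-[4-(tert-butyldimethylsilyloxy)phenyl]propanoate | CC(C)(C)[Si](C)(C)OC(=O)CCc1ccc(O[Si](C)(C)C(C)(C)C)cc1 | intermediate (not isolated)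
33 | 3-[4-(tert-butyldimethylsilyloxy)phenyl]propanoic acid | OC(=O)CCc1ccc(O[Si](C)(C)C(C)(C)C)cc1 | intermediate
34 | C19 ester with free C3–OH, 6-OTBS, aryl OTBS | C[C@H]1C[C@H](O[Si](C)(C)C(C)(C)C)C2=C(CC[C@H](O)[C@]2(C)COC(=O)CCc2ccc(O[Si](C)(C)C(C)(C)C)cc2)[C@]1(C)CCC1=CC(=O)OC1 | intermediate
35 | C3 ketone with 6-OTBS, aryl OTBS | C[C@H]1C[C@H](O[Si](C)(C)C(C)(C)C)C2=C(CCC(=O)[C@]2(C)COC(=O)CCc2ccc(O[Si](C)(C)C(C)(C)C)cc2)[C@]1(C)CCC1=CC(=O)OC1 | intermediate
36 | CNP0301014.1 | C[C@H]1C[C@H](O)C2=C(CCC(=O)[C@]2(C)COC(=O)CCc2ccc(O)cc2)[C@]1(C)CCC1=CC(=O)OC1 | target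

**Totals and risks**

Total step count: 25. Longest linear sequence: 22 steps (steps 1–7, 10–21, 23–25).

Steps most likely to fail:

1. Step 16 (transannular ring formation). The C10 carbonyl sits next to quaternary C9 and may bind the Lewis acid slowly, so that fluoride transfer from boron opens the silylene before the ring closes (loss of a protecting group), or the vinyl cation is quenched externally before oxygen transfer. Fallback: the cyclic silyl ether is exchanged for two acetates before ring formation, so that only esters accompany the ynone and a stronger acid can be used. From 22, HF·pyridine/pyridine (THF, 0 °C) would give the diol ynone F1, and Ac2O/pyridine/4-(dimethylamino)pyridine the ynone diacetate F2. BF3·OEt2 or TfOH in CH2Cl2 would then give the decalin enone diacetate F3 by the same C5–C10 closure. K2CO3 in MeOH would free the decalin enone diol F4, which tBu2Si(OTf)2/2,6-lutidine closes again to 23.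

2. Step 13 (ten-membered ring closure). Bimolecular coupling and reduction of the C–I bond may outrun closure of the medium ring. Fallback: the organochromium route is replaced by soft metalation of the free alkyne. From 17, AgNO3-catalysed protodesilylation (acetone/H2O) would give the terminal alkyne hydroxy ketone F5, and Dess–Martin oxidation the terminal alkyne keto aldehyde F6. A zinc acetylide generated with Zn(OTf)2 and Et3N (toluene, 50 °C, slow addition) should then add to the aldehyde and not to the ketone, returning to 20.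

3. Step 15 (C7 deoxygenation). Hydrogen transfer to the allenyl terminus, or a [3,3] shift of the thiocarbonyl group before fragmentation, would divert the propargylic system. Fallback: an ionic route through a cobalt-stabilised cation. From 20, Co2(CO)8 (CH2Cl2, rt) would give the hexacarbonyldicobalt complex of the propargylic alcohol F7. Et3SiH in large excess with CF3CO2H (CH2Cl2, −10 °C) would reduce the propargylic cation to the deoxygenated hexacarbonyldicobalt complex F8 (Nicholas reduction); the excess silane is meant to outrun participation by the C10 carbonyl. (NH4)2Ce(NO3)6 in acetone (−78 to 0 °C) would then release 22.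

**Further compounds**

F1 | step 16 | diol ynone (ten-membered 5-yn-10-one, 3,19-diol, 9-(2-chloroethyl)) | C1C#C[C@@](C)(CO)[C@@H](O)CCC(=O)[C@](C)(CCCl)[C@H]1C
F2 | step 16 | ynone diacetate (3,19-di-O-acetyl) | C1C#C[C@@](C)(COC(C)=O)[C@@H](OC(C)=O)CCC(=O)[C@](C)(CCCl)[C@H]1C
F3 | step 16 | decalin enone diacetate (6-oxo-5(10)-ene, 3,19-di-O-acetyl) | C[C@H]1CC(=O)C2=C(CC[C@H](OC(C)=O)[C@]2(C)COC(C)=O)[C@]1(C)CCCl
F4 | step 16 | decalin enone diol (6-oxo-5(10)-ene, 3,19-diol) | C[C@H]1CC(=O)C2=C(CC[C@H](O)[C@]2(C)CO)[C@]1(C)CCCl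
F5 | step 13 | terminal alkyne hydroxy ketone (17 without SiMe3) | ClCC[C@](C)([C@@H](C)CO)C(=O)CC[C@@H]1O[Si](C(C)(C)C)(C(C)(C)C)OC[C@]1(C)C#C
F6 | step 13 | terminal alkyne keto aldehyde | ClCC[C@](C)([C@@H](C)C=O)C(=O)CC[C@@H]1O[Si](C(C)(C)C)(C(C)(C)C)OC[C@]1(C)C#C
F7 | step 15 | hexacarbonyldicobalt complex of 20 | OC1C3([Co]4(=C=O)(=C=O)(=C=O)[Co]35(=C=O)(=C=O)=C=O)C45[C@@]2(C)CO[Si](C(C)(C)C)(C(C)(C)C)O[C@H]2CCC(=O)[C@](C)(CCCl)[C@H]1C
F8 | step 15 | hexacarbonyldicobalt complex of 22 | C1C3([Co]4(=C=O)(=C=O)(=C=O)[Co]35(=C=O)(=C=O)=C=O)C45[C@@]2(C)CO[Si](C(C)(C)C)(C(C)(C)C)O[C@H]2CCC(=O)[C@](C)(CCCl)[C@H]1C
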